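**Plan**
1. Retrosynthesis: the six MOM ethers come off last. Ring C of the flavanone is opened at C3–C4, giving its isomer, aldehyde 16. 16 is cut at the C6–C8'' biaryl bond into bromide 15 and the apigenin-derived boronate 4. 15 is cut at O1–C2 into salicylaldehyde 10 and bromohydrin 13.
2. Enabling feature: the C4 carbonyl carbon and O1 sit ortho on ring A, and C2 carries both O1 and the 4-oxyphenyl ring. Ring C is therefore the adduct of an aldehyde C4–H across the enol ether O1–C2(Ar)=C3H2, at the same oxidation level, with no activating group and no allylic hydrogen to isomerise.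
3. Forward: the ring A unit is built from 2-bromoresorcinol (MOM protection, C–H borylation/oxidation to place O1 para to the future biaryl carbon, ortho-formylation). The enol ether follows by Mitsunobu etherification and E2, then Suzuki coupling with the C8 boronate made from apigenin, closure of ring C and deprotection.
4. Stereochemistry: the only stereocentre, C2 (S), is created in the ring closure by a chiral bisphosphine–rhodium catalyst, late and under neutral conditions. The flavone unit is bought at its final oxidation level, so flavanone and flavone never have to be differentiated.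

Key step: step 12

Remark: the target defines only C2; the hindered C6–C8'' axis is left undefined and uncontrolled, so 16–18 are drawn without an axial descriptor.
Remark: the route is written for the ligand enantiomer that leads to 2S.

**Route**

Step 1
Reactants: 1 apigenin
Product: 2 5,7-bis(methoxymethoxy)-2-[4-(methoxymethoxy)phenyl]-4H-chromen-4-one
Conditions: NaH (4 equiv.), MOMCl (4.5 equiv.), DMF, 0 °C to rt
Reagents that add atoms: chloromethyl methyl ether (MOMCl), COCCl
Why: Williamson-type O-alkylation of all three phenoxides, with excess NaH in DMF so that the hydrogen-bonded 5-OH is also capped; this is needed to steer the next step to C8.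

Step 2
Reactants: 2 tri-O-MOM-apigenin
Product: 3 8-iodo-5,7-bis(methoxymethoxy)-2-[4-(methoxymethoxy)phenyl]-4H-chromen-4-one
Conditions: NIS (1.1 equiv.), DMF, rt to 40 °C, dark
Reagents that add atoms: N-iodosuccinimide, O=C1CCC(=O)N1I
Why: Electrophilic aromatic iodination under neutral conditions, which in 5-O-alkylated 5,7-dioxygenated flavones should go to C8 (ortho to O7 and O1, para to O5) and not to C6.

Step 3
Reactants: 3 8-iodoflavone
Product: 4 5,7-bis(methoxymethoxy)-2-[4-(methoxymethoxy)phenyl]-8-(4,4,5,5-tetramethyl-1,3,2-dioxaborolan-2-yl)-4H-chromen-4-one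
Conditions: pinacolborane (3 equiv.), Et3N (4 equiv.), PdCl2(MeCN)2 (4 mol%), SPhos (12 mol%), 1,4-dioxane, 100 °C
Reagents that add atoms: pinacolborane, CC1(C)OBOC1(C)C
Why: Palladium-catalysed Masuda borylation with pinacolborane, the variant suited to electron-rich, doubly ortho-substituted aryl iodides, should turn C8 into the nucleophilic coupling site without touching the pyranone.

Step 4
Reactants: 5 2-bromoresorcinol (2-bromobenzene-1,3-diol)
Product: 6 2-bromo-1,3-bis(methoxymethoxy)benzene
Conditions: MOMCl (2.5 equiv.), iPr2NEt (3 equiv.), CH2Cl2, 0 °C to rt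
Reagents that add atoms: chloromethyl methyl ether (MOMCl), COCCl
Why: Standard O-alkylation of both phenols; MOM carries no aryl C–H bonds that could compete in the next step.

Step 5
Reactants: 6 2-bromo-1,3-bis(methoxymethoxy)benzene
Product: 8 4-bromo-3,5-bis(methoxymethoxy)phenol, via arylboronate ester 7 (not isolated)
Conditions: [Ir(OMe)(cod)]2 (1.5 mol%), 4,4'-di-tert-butyl-2,2'-bipyridine (3 mol%), B2pin2 (0.6 equiv.), THF, 80 °C; then 30% H2O2, aq. NaOH, 0 °C
Reagents that add atoms: hydrogen peroxide, OO (the phenol oxygen); bis(pinacolato)diboron, CC1(C)OB(B2OC(C)(C)C(C)(C)O2)OC1(C)C (boron of 7 only)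
Why: Sterically governed iridium-catalysed C–H borylation should reach only the C–H without an ortho substituent (para to Br), and oxidation of the C–B bond places the future O1 para to the future biaryl carbon without regiochemical ambiguity.

Step 6
Reactants: 8 4-bromo-3,5-bis(methoxymethoxy)phenol
Product: 10 3-bromo-6-hydroxy-2,4-bis(methoxymethoxy)benzaldehyde, via salicyl alcohol 9 (not isolated)
Conditions: MgCl2 (2 equiv.), Et3N (4 equiv.), (CH2O)n (6 equiv.), MeCN, reflux
Reagents that add atoms: paraformaldehyde (as formaldehyde), C=O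
Why: Magnesium-mediated ortho-formylation (Casnati–Skattebøl): the magnesium phenoxide directs hydroxymethylation to the ortho carbon and a second formaldehyde oxidises the benzylic alkoxide by hydride transfer; the two ortho sites of 8 are equivalent.

Step 7
Reactants: 11 4-(methoxymethoxy)benzaldehyde
Product: 12 1-ethenyl-4-(methoxymethoxy)benzene
Conditions: Ph3PCH3Br (1.3 equiv.), KOtBu (1.3 equiv.), THF, 0 °C to rt
Reagents that add atoms: methyltriphenylphosphonium bromide, C[P+](c1ccccc1)(c1ccccc1)c1ccccc1.[Br-]
Why: Wittig methylenation of a non-enolisable aryl aldehyde.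

Step 8
Reactants: 12 1-ethenyl-4-(methoxymethoxy)benzene
Product: 13 racemic 2-bromo-1-[4-(methoxymethoxy)phenyl]ethanol
Conditions: NBS (1.1 equiv.), DMSO/H2O, 0 to 10 °C
Reagents that add atoms: N-bromosuccinimide, O=C1CCC(=O)N1Br; water, O
Why: Bromohydrin formation in which water opens the bromonium ion at the benzylic carbon (Markovnikov); the product is racemic, and this centre is removed in step 10.

Step 9
Reactants: 10 3-bromo-6-hydroxy-2,4-bis(methoxymethoxy)benzaldehyde; 13 racemic 2-bromo-1-[4-(methoxymethoxy)phenyl]ethanol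
Product: 14 racemic 3-bromo-6-{2-bromo-1-[4-(methoxymethoxy)phenyl]ethoxy}-2,4-bis(methoxymethoxy)benzaldehyde
Conditions: PPh3 (1.5 equiv.), DIAD (1.5 equiv.), THF, 0 °C to rt
Reagents that add atoms: none
Why: Mitsunobu etherification, in which the acidic, hydrogen-bonded salicylaldehyde phenol attacks the activated benzylic carbinol carbon and so forms the O1–C2 bond.

Step 10
Reactants: 14 racemic bromoethyl aryl ether
Product: 15 3-bromo-2,4-bis(methoxymethoxy)-6-({1-[4-(methoxymethoxy)phenyl]ethenyl}oxy)benzaldehyde
Conditions: KOtBu (1.5 equiv.), THF, −20 to 0 °C; Et3N-deactivated silica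
Reagents that add atoms: none
Why: E2 dehydrobromination in which the only β-hydrogen is the benzylic C2–H, so the 1,1-disubstituted aryl 1-arylvinyl ether is the only possible alkene; the aldehyde has no α-hydrogen and the aryl bromide has no ortho hydrogen.

Step 11
Reactants: 15 bromo enol ether aldehyde; 4 flavone C8 pinacol boronate
Product: 16 2,4-bis(methoxymethoxy)-3-{5,7-bis(methoxymethoxy)-2-[4-(methoxymethoxy)phenyl]-4-oxo-4H-chromen-8-yl}-6-({1-[4-(methoxymethoxy)phenyl]ethenyl}oxy)benzaldehyde
Conditions: Pd(OAc)2 (10 mol%), SPhos (20 mol%), K3PO4 (3 equiv.), toluene/H2O 10:1, 90 °C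
Reagents that add atoms: none
Why: Suzuki–Miyaura coupling with a dialkylbiarylphosphine ligand designed for tetra-ortho-substituted biaryls should form the C6–C8'' bond, while the aldehyde and the acid-labile enol ether tolerate the basic medium.

Step 12
Reactants: 16 biaryl 2-(1-arylvinyloxy)benzaldehyde
Product: 17 (2S)-5,7-bis(methoxymethoxy)-2-[4-(methoxymethoxy)phenyl]-6-{5,7-bis(methoxymethoxy)-2-[4-(methoxymethoxy)phenyl]-4-oxo-4H-chromen-8-yl}-2,3-dihydro-4H-chromen-4-one
Conditions: [Rh(cod)Cl]2 (5 mol%), DTBM-SEGPHOS (11 mol%, the antipode that gives (2S)-17), Na[B(3,5-(CF3)2C6H3)4] (10 mol%), 1,4-dioxane, 60 °C, degassed and anhydrous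
Reagents that add atoms: none
Why: Proposed new method: cationic monovalent rhodium inserts into the aldehyde C–H bond of 16 to give an acyl rhodium hydride (trivalent rhodium) chelated by the adjacent aryl ether oxygen, the hydride migrates to C2 of the bound enol ether so that rhodium becomes attached to the terminal carbon C3, and C–C reductive elimination from the resulting seven-membered acyl–alkyl rhodacycle forms the C3–C4 bond and releases the catalyst. The closest known reaction type is the rhodium–bisphosphine-catalysed enantioselective endo-hydroacylation of ortho-allylbenzaldehydes carrying 1,1-disubstituted alkenes, which gives 3-substituted tetralones; here the benzylic CH2 of the tether is replaced by the ether oxygen O1 and the alkene is an enol ether, a substrate class on which this closure has not been shown. Ring C closes in a formal 6-endo-trig mode, the acyl carbon C4 bonding to the terminal alkene carbon C3. The only new stereocentre, C2, is created in the hydride insertion, where the chiral bisphosphine decides which enantiotopic face of the 1,1-disubstituted alkene receives the hydride (catalyst control). The step needs selectivity for the six-membered ketone over the five-membered benzofuranone, over decarbonylation and over β-aryloxy elimination: the aryl and oxygen substituents on C2 disfavour a tertiary rhodium–carbon bond and reductive elimination to a quaternary carbon, the alkene has no allylic hydrogen and cannot isomerise, and ether chelation holds the acyl hydride against loss of CO. The medium is neutral and aprotic, so the base-labile C2 centre and the flavone of the second unit should stay untouched.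

Step 13
Reactants: 17 hexa-O-MOM-protected (2S)-flavanone–flavone
Product: 18 8-[(2S)-5,7-dihydroxy-2-(4-hydroxyphenyl)-4-oxo-3,4-dihydro-2H-chromen-6-yl]-5,7-dihydroxy-2-(4-hydroxyphenyl)-4H-chromen-4-one (target)
Conditions: HCl (1.25 M in MeOH), THF, 40 °C
Reagents that add atoms: none
Why: Acid-catalysed acetal exchange should cleave all six MOM ethers as dimethoxymethane under base-free conditions, which avoids the retro-oxa-Michael pathway that would racemise C2.

**Compound list**
1 | apigenin | O=c1cc(-c2ccc(O)cc2)oc2cc(O)cc(O)c12 | starting material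
2 | 5,7-bis(methoxymethoxy)-2-[4-(methoxymethoxy)phenyl]-4H-chromen-4-one | COCOc1ccc(-c2cc(=O)c3c(OCOC)cc(OCOC)cc3o2)cc1 | intermediate
3 | 8-iodo-5,7-bis(methoxymethoxy)-2-[4-(methoxymethoxy)phenyl]-4H-chromen-4-one | COCOc1ccc(-c2cc(=O)c3c(OCOC)cc(OCOC)c(I)c3o2)cc1 | intermediate
4 | 5,7-bis(methoxymethoxy)-2-[4-(methoxymethoxy)phenyl]-8-(4,4,5,5-tetramethyl-1,3,2-dioxaborolan-2-yl)-4H-chromen-4-one | COCOc1ccc(-c2cc(=O)c3c(OCOC)cc(OCOC)c(B4OC(C)(C)C(C)(C)O4)c3o2)cc1 | intermediate
5 | 2-bromoresorcinol | Oc1cccc(O)c1Br | starting material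
6 | 2-bromo-1,3-bis(methoxymethoxy)benzene | COCOc1cccc(OCOC)c1Br | intermediate
7 | 2-[4-bromo-3,5-bis(methoxymethoxy)phenyl]-4,4,5,5-tetramethyl-1,3,2-dioxaborolane | COCOc1cc(B2OC(C)(C)C(C)(C)O2)cc(OCOC)c1Br | intermediate (not isolated)
8 | 4-bromo-3,5-bis(methoxymethoxy)phenol | COCOc1cc(O)cc(OCOC)c1Br | intermediate
9 | 4-bromo-2-(hydroxymethyl)-3,5-bis(methoxymethoxy)phenol (as its magnesium phenoxide) | OCc1c(O)cc(OCOC)c(Br)c1OCOC | intermediate (not isolated)
10 | 3-bromo-6-hydroxy-2,4-bis(methoxymethoxy)benzaldehyde | O=Cc1c(O)cc(OCOC)c(Br)c1OCOC | intermediate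
11 | 4-(methoxymethoxy)benzaldehyde | COCOc1ccc(C=O)cc1 | starting material
12 | 1-ethenyl-4-(methoxymethoxy)benzene | COCOc1ccc(C=C)cc1 | intermediate
13 | racemic 2-bromo-1-[4-(methoxymethoxy)phenyl]ethanol | COCOc1ccc(C(O)CBr)cc1 | intermediate
14 | racemic 3-bromo-6-{2-bromo-1-[4-(methoxymethoxy)phenyl]ethoxy}-2,4-bis(methoxymethoxy)benzaldehyde | O=Cc1c(OC(CBr)c2ccc(OCOC)cc2)cc(OCOC)c(Br)c1OCOC | intermediate
15 | 3-bromo-2,4-bis(methoxymethoxy)-6-({1-[4-(methoxymethoxy)phenyl]ethenyl}oxy)benzaldehyde | O=Cc1c(OC(=C)c2ccc(OCOC)cc2)cc(OCOC)c(Br)c1OCOC | intermediate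
16 | 2,4-bis(methoxymethoxy)-3-{5,7-bis(methoxymethoxy)-2-[4-(methoxymethoxy)phenyl]-4-oxo-4H-chromen-8-yl}-6-({1-[4-(methoxymethoxy)phenyl]ethenyl}oxy)benzaldehyde | O=Cc1c(OC(=C)c2ccc(OCOC)cc2)cc(OCOC)c(-c2c(OCOC)cc(OCOC)c3c(=O)cc(-c4ccc(OCOC)cc4)oc23)c1OCOC | intermediate
17 | (2S)-5,7-bis(methoxymethoxy)-2-[4-(methoxymethoxy)phenyl]-6-{5,7-bis(methoxymethoxy)-2-[4-(methoxymethoxy)phenyl]-4-oxo-4H-chromen-8-yl}-2,3-dihydro-4H-chromen-4-one | O=C1C[C@@H](c2ccc(OCOC)cc2)Oc2cc(OCOC)c(-c3c(OCOC)cc(OCOC)c4c(=O)cc(-c5ccc(OCOC)cc5)oc34)c(OCOC)c21 | intermediate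
18 | 8-[(2S)-5,7-dihydroxy-2-(4-hydroxyphenyl)-4-oxo-3,4-dihydro-2H-chromen-6-yl]-5,7-dihydroxy-2-(4-hydroxyphenyl)-4H-chromen-4-one | O=C1C[C@@H](c2ccc(O)cc2)Oc2cc(O)c(-c3c(O)cc(O)c4c(=O)cc(-c5ccc(O)cc5)oc34)c(O)c21 | target

**Step count and risks**
Total steps: 13. Longest linear sequence: 8 steps (steps 4, 5, 6, 9, 10, 11, 12, 13, from 2-bromoresorcinol).

Steps most likely to fail:

1. Step 12. The acyl rhodium hydride may lose CO, the alkyl rhodium intermediate may undergo β-aryloxy elimination, or the hydride insertion may show poor facial selectivity. The fallback uses known chemistry, sets out from 13 and 10, uses 4, and comes back at 17. It sets C2 before ring closure and closes the same C3–C4 bond by the NHC-catalysed intramolecular alkylation of an aldehyde known for 2-(2-haloethoxy)benzaldehydes. Racemic 13 is oxidised with Dess–Martin periodinane (NaHCO3, CH2Cl2) to 2-bromo-1-[4-(methoxymethoxy)phenyl]ethan-1-one F1. CBS reduction (BH3·SMe2, (S)-2-methyl-CBS-oxazaborolidine, THF) should give (S)-2-bromo-1-[4-(methoxymethoxy)phenyl]ethanol F2. Mitsunobu coupling of F2 with 10 (PPh3, DIAD, toluene, −20 °C) with inversion should give (R)-3-bromo-6-{2-bromo-1-[4-(methoxymethoxy)phenyl]ethoxy}-2,4-bis(methoxymethoxy)benzaldehyde F3. Suzuki coupling of F3 with 4 under the conditions of step 11 should give the biaryl (R)-bromoethyl ether aldehyde F4. A thiazolium salt precatalyst and DBU in 1,4-dioxane should then turn F4 into 17 through the Breslow intermediate and SN2 displacement of the primary bromide, leaving C2 untouched. This path depends on inversion at an ionisation-prone benzylic carbinol and on a basic cyclisation, which is why it is kept in reserve.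

2. Step 11. Transmetalation at two doubly ortho-oxygenated centres may be slow, so protodeboronation of 4 could outrun coupling. The fallback sets out from 3 and 15 and comes back at 16; it replaces boron by zinc. Direct insertion of zinc dust into 3 (Zn, LiCl, THF, 50 °C) should give {5,7-bis(methoxymethoxy)-2-[4-(methoxymethoxy)phenyl]-4-oxo-4H-chromen-8-yl}zinc iodide F5. Negishi coupling of F5 with 15 (Pd2(dba)3, RuPhos, THF/NMP, 60 °C) should give 16. This also bypasses step 3.

3. Step 9. The electron-rich benzylic oxyphosphonium may ionise and eliminate instead of being substituted by the hindered phenol. The fallback sets out from 12 and 10 and comes back at 14; it replaces redox condensation by alkylation with a benzylic halide. Addition of bromine to 12 (pyridinium tribromide, CH2Cl2, 0 °C) should give 1-(1,2-dibromoethyl)-4-(methoxymethoxy)benzene F6. The phenoxide of 10 (K2CO3, MeCN, rt) should displace the activated benzylic bromide of F6 and leave the primary bromide in place, giving 14.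

**Further compounds**
F1 | step 12 | 2-bromo-1-[4-(methoxymethoxy)phenyl]ethan-1-one | COCOc1ccc(C(=O)CBr)cc1
F2 | step 12 | (S)-2-bromo-1-[4-(methoxymethoxy)phenyl]ethanol | COCOc1ccc([C@H](O)CBr)cc1
F3 | step 12 | (R)-3-bromo-6-{2-bromo-1-[4-(methoxymethoxy)phenyl]ethoxy}-2,4-bis(methoxymethoxy)benzaldehyde | O=Cc1c(O[C@@H](CBr)c2ccc(OCOC)cc2)cc(OCOC)c(Br)c1OCOC
F4 | step 12 | 6-{(1R)-2-bromo-1-[4-(methoxymethoxy)phenyl]ethoxy}-2,4-bis(methoxymethoxy)-3-{5,7-bis(methoxymethoxy)-2-[4-(methoxymethoxy)phenyl]-4-oxo-4H-chromen-8-yl}benzaldehyde | O=Cc1c(O[C@@H](CBr)c2ccc(OCOC)cc2)cc(OCOC)c(-c2c(OCOC)cc(OCOC)c3c(=O)cc(-c4ccc(OCOC)cc4)oc23)c1OCOC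
F5 | step 11 | {5,7-bis(methoxymethoxy)-2-[4-(methoxymethoxy)phenyl]-4-oxo-4H-chromen-8-yl}zinc iodide | COCOc1ccc(-c2cc(=O)c3c(OCOC)cc(OCOC)c([Zn]I)c3o2)cc1
F6 | step 9 | 1-(1,2-dibromoethyl)-4-(methoxymethoxy)benzene | COCOc1ccc(C(Br)CBr)cc1
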